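## The problem

Target 17 is [(1S,2R,3S,4R,5R,6S)-2,3-diacetoxy-4,5-dihydroxy-7-oxabicyclo[4.1.0]heptan-1-yl]methyl benzoate. Its carbons are numbered C1 (quaternary oxirane carbon), C2 and C3 (acetoxy carbons), C4 and C5 (carbinol carbons), C6 (oxirane CH) and C7 (exocyclic CH2OBz); this numbering is kept for every intermediate.

A cyclohexane with six contiguous stereocentres is fused to an oxirane across C1–C6, and C1 is fully substituted. The oxygens on C2 to C5 alternate from face to face. The oxirane oxygen lies on the face of the C2 and C4 oxygens (the α-face below), opposite to C7. An oxirane cis to the neighbouring C2 oxygen is not what epoxidation of a C1=C6 alkene or enone beside a C2 ether would be expected to give, since such reagents enter anti to that substituent.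

Five oxygens fall into three classes (acetates at C2 and C3, free hydroxyls at C4 and C5, a benzoate at primary C7), so the protecting groups must tell these apart. The oxirane is sensitive to acid and nucleophiles. The C3 acetate can migrate to the C4 hydroxyl under base, and the C5 hydroxyl is trans to the oxirane oxygen and can trigger a Payne rearrangement once it is an alkoxide. The last steps must therefore avoid hydroxide and alkoxide.

C2 to C4 form a xylo triad that is identical with C2 to C4 of D-glucose and can be bought. Once these three substituents sit equatorial on a chair they can control C1 and C6 through the way the ring closes, and then C5 through the face of a C5 carbonyl. The enabling feature is that the C1–C6 bond belongs to both rings, C1 is an oxygen-bearing carbon without hydrogen, and C5 next to C6 can be a carbonyl. That is the pattern left by a Darzens condensation of a C6 α-chloro carbanion with a C1 ketone.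

## Retrosynthesis

**17 back to triol 14.** The bonds cut are the two O–Si bonds (17 from bis-silyl ether 16), the two acetyl C–O bonds (16 from diol 15) and the benzoyl C–O bond (15 from triol 14). The free C4 and C5 hydroxyls are unveiled last, by buffered fluoride, because that is the only late operation that needs neither base nor hydrogen. C7 differs from C2 and C3 by being primary, so one benzyl class can serve all three and fall in a single hydrogenolysis (14 from tribenzyl ether 13), where three orthogonal groups would cost extra steps. The forward steps must spare the oxirane on hydrogenolysis, acylate the primary hydroxyl first, and desilylate without acyl shift.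

**13 back to epoxy ketone 11.** The C5 O–Si bond (13 from alcohol 12) and the C5–H bond (12 from ketone 11) are cut. A C5 carbonyl is what the ring-forming step needs in any case, since it acidifies C6. C5 is therefore best set after the rings exist, when the half-chair fixes the faces. The reduction must deliver hydride on the α-face so that the hydroxyl ends up equatorial, trans to the C4 oxygen and to the oxirane oxygen.

**11 back to chloro diketone 8.** C1–C6 and C6–O are cut together (Darzens disconnection, via enolate 9 and aldolate 10). The neighbouring cut, epoxidation of a preformed C1=C6 enone or alkene, would be expected to place the oxirane anti to the C2 ether, which is the wrong face. The Darzens closure instead ties the oxirane face to the chair of the aldolate. The precursor loses both rings and two stereocentres: 8 is an acyclic chain with three stereocentres. The forward step needs enolisation at C6 in preference to C2, C4 and C7, a reversible aldol, and trans-diaxial oxirane closure.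

**8 back to lactol 6.** The two carbonyl groups are returned to carbinols (8 from diol 7) and the C1–C7 bond is cut (7 from lactol 6 and a benzyloxymethyl Grignard reagent). C1 to C6 of 8 are the six carbons of a 6-chloro-6-deoxy-D-glucose, so only C7 is missing, and a one-carbon nucleophile adds to the anomeric carbon of a lactol in a standard way. The new carbinol configuration is irrelevant because it is oxidised. The forward oxidation must convert both alcohols before either hydroxy ketone can close to a hemiketal.

**6 back to thioglucoside 1.** Only functional groups change: anomeric hydroxyl from S-ethyl (6 from 5), O4 silyl ether (5 from 4), C6 chloride from the primary hydroxyl (4 from diol 3), acetal removal (3 from 2) and benzylation of O2 and O3 (2 from 1). Building the chain from a four-carbon chiral unit would need two C–C bond formations and a diastereoselective carbonyl addition to set C4. Here six of seven carbons and all three stereocentres are bought, and the benzylidene acetal of 1 singles out exactly the two oxygens (O4, O6) that need separate treatment. Written with C1 on top, 8 has C2–O right, C3–O left, C4–O right, which is the D-gluco pattern.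

## Roads not taken

**Alternative 1: palladium allylation converging two C1 epimers.** The bond made is the tertiary C1–O bond. Zerovalent palladium (Pd2(dba)3 with a chiral diphosphine) would ionise both C1 epimers of vinyl oxirane A1 to interconverting π-allyl complexes, and hydrogen carbonate carried on the C7 oxygen would attack the tertiary terminus to give cyclic carbonate A2 with one C1 configuration.
- Merits: C1 is set by the catalyst and not by substrate conformation, the conditions are neutral, and no base-sensitive 1,5-diketone is involved. On control of C1 this road is stronger than the chosen one.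
- Weak points: it makes one C–O bond and one stereocentre but no ring. The carbocycle would still have to come from ring-closing metathesis of the two vinyl groups of A2. The C5 oxygen and the oxirane would then have to be placed on the resulting C5=C6 alkene, each with its own facial problem. The ligand must also override three existing stereocentres at a hindered tertiary terminus.
- Against it the chosen plan sets both rings, C1 and C6 in one operation, and leaves the C5 carbonyl in place for the last stereocentre.

**Alternative 2: dibromocarbene ring expansion.** The cuts are C1–C2 and C1–C6. Dibromocarbene (CHBr3, KOC(CH3)3) would add to silyl enol ether A3 and the dibromocyclopropane would open to 2-bromocyclohexenone A4, with the ketone at C2 and bromine on C1.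
- Merits: ring expansion of this kind is dependable and the vinyl bromide is a handle for C7. After reduction of the C2 ketone, an allylic C2 hydroxyl could direct a peracid to the α-face. For the oxirane face this is as good as, or better than, conformational control.
- Weak points: A3 already contains a carbocycle with three stereocentres that must be made first. Its formation and the strongly basic carbene conditions expose a β-alkoxy ketone system to elimination and an α-alkoxy centre to epimerisation. The key step creates no stereocentre, and C7, C2 and the oxirane still need separate steps.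
- The chosen plan answers with a much shorter path in which the same step that closes the ring also sets the oxirane.

**Alternative 3: benzoate-triggered oxirane relay.** The cuts are C7–O (benzoate) and C6–O. CsO2CPh would open spiro-oxirane mesylate A5 at C7, and the freed C1 alkoxide would displace the axial C6 mesylate to give fused oxirane A6 with the benzoate in place.
- Merits: the step is stereospecific (C1–O kept, C6 inverted), so no facial selectivity is at stake, and it installs the benzoate directly. In both respects it is better than the chosen plan, which needs a conformational argument and a late selective benzoylation.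
- Weak points: A5 is a fully built C-branched cyclitol. All six ring stereocentres, the spiro-oxirane configuration at C1, an axial sulfonate at C6 and two orthogonal ether classes must be prepared beforehand. Direct substitution or elimination of the axial mesylate competes.
- The chosen plan sets against this that its precursor 8 is an acyclic glucose-derived chain reached in seven steps, with ring, oxirane and two stereocentres arising together.

Key step: step 8

Assumption: commercial 1 carries the usual (R)-benzylidene acetal (phenyl equatorial); this centre is removed in step 2 and plays no role. Compound 2 is itself sold, but its preparation is counted.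

## Route

Step 1
Reactants: 1 ethyl 4,6-O-benzylidene-1-thio-β-D-glucopyranoside
Product: 2 ethyl 2,3-di-O-benzyl-4,6-O-benzylidene-1-thio-β-D-glucopyranoside
Conditions: BnBr, NaH, n-Bu4NI (cat.), DMF, 0 °C → rt
Reagents that add atoms: benzyl bromide, BrCc1ccccc1
Why: Williamson etherification; acetal and thioethyl group are inert to alkoxide, so only O2 and O3 are benzylated.

Step 2
Reactants: 2 ethyl 2,3-di-O-benzyl-4,6-O-benzylidene-1-thio-β-D-glucopyranoside
Product: 3 ethyl 2,3-di-O-benzyl-1-thio-β-D-glucopyranoside
Conditions: AcOH/H2O (4:1), 60 °C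
Reagents that add atoms: none
Why: Acid-catalysed acetal hydrolysis; benzyl ethers and the thioglycoside (no thiophilic promoter present) survive, freeing O4 and O6.

Step 3
Reactants: 3 ethyl 2,3-di-O-benzyl-1-thio-β-D-glucopyranoside
Product: 4 ethyl 2,3-di-O-benzyl-6-chloro-6-deoxy-1-thio-β-D-glucopyranoside
Conditions: PPh3, CCl4, pyridine, 0 → 50 °C
Reagents that add atoms: carbon tetrachloride, ClC(Cl)(Cl)Cl
Why: Appel chlorination; the primary hydroxyl forms the alkoxyphosphonium ion and is displaced (SN2) much faster than the flanked secondary C4 hydroxyl, and the thioether does not react.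

Step 4
Reactants: 4 ethyl 2,3-di-O-benzyl-6-chloro-6-deoxy-1-thio-β-D-glucopyranoside
Product: 5 ethyl 2,3-di-O-benzyl-4-O-(tert-butyldimethylsilyl)-6-chloro-6-deoxy-1-thio-β-D-glucopyranoside
Conditions: TBSOTf, 2,6-lutidine, CH2Cl2, 0 °C
Reagents that add atoms: tert-butyldimethylsilyl trifluoromethanesulfonate, CC(C)(C)[Si](C)(C)OS(=O)(=O)C(F)(F)F
Why: Silylation of a hindered secondary alcohol with a silyl triflate; this ether marks O4 as one of the two oxygens that end free, and it tolerates all later steps up to the last.

Step 5
Reactants: 5 ethyl 2,3-di-O-benzyl-4-O-(tert-butyldimethylsilyl)-6-chloro-6-deoxy-1-thio-β-D-glucopyranoside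
Product: 6 2,3-di-O-benzyl-4-O-(tert-butyldimethylsilyl)-6-chloro-6-deoxy-D-glucopyranose (anomeric mixture)
Conditions: NBS, NaHCO3, acetone/H2O (9:1), −15 → 0 °C
Reagents that add atoms: water, O
Why: Oxidative hydrolysis of a thioglycoside (bromosulfonium ion, loss of sulfur, capture of the oxocarbenium ion by water); ethers and the primary chloride are untouched under buffered conditions.

Step 6
Reactants: 6 2,3-di-O-benzyl-4-O-(tert-butyldimethylsilyl)-6-chloro-6-deoxy-D-glucopyranose
Product: 7 (3S,4R,5R,6S)-1,3,4-tris(benzyloxy)-5-[(tert-butyldimethylsilyl)oxy]-7-chloroheptane-2,6-diol (both C2 epimers of the heptane chain)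
Conditions: BnOCH2MgCl (4 equiv; from BnOCH2Cl, Mg, cat. HgCl2, THF, −10 °C), THF, −20 → 0 °C; aq NH4Cl
Reagents that add atoms: benzyloxymethylmagnesium chloride, Cl[Mg]COCc1ccccc1
Why: Grignard addition to the open-chain aldehyde form of a lactol forms C1–C7; the new carbinol centre is oxidised next, so its configuration does not matter, and magnesium chlorohydrin alkoxides close to oxiranes only slowly at or below 0 °C.

Step 7
Reactants: 7 (3S,4R,5R,6S)-1,3,4-tris(benzyloxy)-5-[(tert-butyldimethylsilyl)oxy]-7-chloroheptane-2,6-diol
Product: 8 (3R,4R,5S)-1,3,4-tris(benzyloxy)-5-[(tert-butyldimethylsilyl)oxy]-7-chloroheptane-2,6-dione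
Conditions: (COCl)2, DMSO, CH2Cl2, −78 °C; Et3N, −78 → −30 °C; pH 7 buffer, cold
Reagents that add atoms: none
Why: Swern oxidation; both secondary alcohols become alkoxysulfonium ions at −78 °C before base is added, so neither hydroxy ketone can escape as a six-membered hemiketal, and the cold buffered quench limits contact of the 1,5-diketone with amine.

Step 8
Reactants: 8 (3R,4R,5S)-1,3,4-tris(benzyloxy)-5-[(tert-butyldimethylsilyl)oxy]-7-chloroheptane-2,6-dione
Product: 11 (1R,3S,4R,5R,6R)-4,5-bis(benzyloxy)-6-[(benzyloxy)methyl]-3-[(tert-butyldimethylsilyl)oxy]-7-oxabicyclo[4.1.0]heptan-2-one, via cesium chloro enolate 9 (not isolated), via cesium chlorohydrin aldolate 10 (not isolated)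
Conditions: Cs2CO3 (1.5 equiv), MeCN, −20 → 0 °C
Reagents that add atoms: none
Why: Carbonate removes a proton from C6, the most acidic site because it is flanked by the C5 carbonyl and chlorine, to give enolate 9. Its carbon adds to the C1 ketone, which two α-alkoxy groups make strongly electrophilic, in a 6-(enolendo)-exo-trig aldol that forms C1–C6 and the carbocycle (aldolate 10). The C1 alkoxide then displaces chloride at C6 in a 3-exo-tet SN2 step that forms C6–O and the oxirane; the closest known reaction type is the intramolecular Darzens condensation of an α-chloro ketone with a ketone. C1 is controlled by the chair of the reversibly formed aldolate: with the C2, C3 and C4 ethers and the C7 arm equatorial the alkoxide is axial on the α-face and can reach the back of an axial C6–Cl bond, whereas the C1 epimer would need the triaxial chair or a boat to close. C6 follows from inversion at the axial chloride, and the equatorial chloro epimer is returned to the pool by enolisation or retro-aldol. The step needs enolisation at C6 and not at C2, C4 or C7, which would lead to loss of the C3 benzyloxy group, epimerisation or ring closure in the reverse sense onto C5; the extra acidity given by chlorine, a weak heterogeneous base, low temperature and the irreversible oxirane closure are relied on for this. C4 stays α to the ketone in 11 but already has its more stable equatorial configuration.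

Step 9
Reactants: 11 (1R,3S,4R,5R,6R)-4,5-bis(benzyloxy)-6-[(benzyloxy)methyl]-3-[(tert-butyldimethylsilyl)oxy]-7-oxabicyclo[4.1.0]heptan-2-one
Product: 12 (1S,2S,3R,4R,5R,6S)-4,5-bis(benzyloxy)-6-[(benzyloxy)methyl]-3-[(tert-butyldimethylsilyl)oxy]-7-oxabicyclo[4.1.0]heptan-2-ol (C5 hydroxyl trans to the C4 silyloxy group and to the oxirane oxygen)
Conditions: NaBH4, CeCl3·7H2O, MeOH, −78 °C
Reagents that add atoms: none
Why: Luche reduction; hydride is expected to enter along the axial trajectory on the α-face, giving the equatorial C5 alcohol, which is also the trans sense expected for cerium-assisted borohydride reduction of 2,3-epoxycyclohexanones; the near-neutral medium avoids Payne rearrangement.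

Step 10
Reactants: 12 (1S,2S,3R,4R,5R,6S)-4,5-bis(benzyloxy)-6-[(benzyloxy)methyl]-3-[(tert-butyldimethylsilyl)oxy]-7-oxabicyclo[4.1.0]heptan-2-ol
Product: 13 C5 tert-butyldimethylsilyl ether of 12 (C2, C3, C7 benzyl ethers; C4, C5 silyl ethers; ring configuration as in 17)
Conditions: TBSOTf, 2,6-lutidine, CH2Cl2, −78 → 0 °C
Reagents that add atoms: tert-butyldimethylsilyl trifluoromethanesulfonate, CC(C)(C)[Si](C)(C)OS(=O)(=O)C(F)(F)F
Why: Silyl triflate silylation with a non-nucleophilic base; no C5 alkoxide is formed, so the oxirane cannot migrate.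

Step 11
Reactants: 13 C5 tert-butyldimethylsilyl ether of 12
Product: 14 C2,C3,C7-triol with C4 and C5 tert-butyldimethylsilyl ethers (ring configuration as in 17)
Conditions: H2 (1 atm), 10% Pd/C, EtOAc, rt
Reagents that add atoms: none
Why: Hydrogenolysis of three benzyl ethers; the oxirane is neither benzylic nor allylic and silyl ethers are stable in ethyl acetate.

Step 12
Reactants: 14 C2,C3,C7-triol with C4 and C5 tert-butyldimethylsilyl ethers
Product: 15 C7 benzoate of 14 (C2, C3 free hydroxyls; ring configuration as in 17)
Conditions: BzCl (1.05 equiv), pyridine, CH2Cl2, −40 → −20 °C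
Reagents that add atoms: benzoyl chloride, O=C(Cl)c1ccccc1
Why: Selective acylation of the one primary alcohol beside two flanked secondary alcohols with one equivalent of acid chloride at low temperature.

Step 13
Reactants: 15 C7 benzoate of 14
Product: 16 C2,C3-diacetate of 15 (4,5-bis-O-silyl ether of 17)
Conditions: Ac2O, pyridine, DMAP (cat.), CH2Cl2, 0 °C → rt
Reagents that add atoms: acetic anhydride, CC(=O)OC(C)=O
Why: DMAP-catalysed acetylation of the two remaining secondary hydroxyls; no base strong enough to move silyl or acyl groups is present.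

Step 14
Reactants: 16 C2,C3-diacetate of 15
Product: 17 [(1S,2R,3S,4R,5R,6S)-2,3-diacetoxy-4,5-dihydroxy-7-oxabicyclo[4.1.0]heptan-1-yl]methyl benzoate
Conditions: HF·pyridine, pyridine, THF, 0 °C → rt
Reagents that add atoms: none
Why: Fluoride cleavage of both Si–O bonds under buffered, slightly acidic conditions; the absence of alkoxide suppresses acetyl migration from O3 to O4 and Payne rearrangement at C5, and the electron-poor trisubstituted oxirane should tolerate the reagent.

## Compound list

1 | ethyl 4,6-O-[(R)-benzylidene]-1-thio-β-D-glucopyranoside | CCS[C@H]1[C@H](O)[C@@H](O)[C@@H]2O[C@H](c3ccccc3)OC[C@H]2O1 | starting material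
2 | ethyl 2,3-di-O-benzyl-4,6-O-[(R)-benzylidene]-1-thio-β-D-glucopyranoside | CCS[C@H]1[C@H](OCc3ccccc3)[C@@H](OCc3ccccc3)[C@@H]2O[C@H](c3ccccc3)OC[C@H]2O1 | intermediate
3 | ethyl 2,3-di-O-benzyl-1-thio-β-D-glucopyranoside | CCS[C@H]1[C@H](OCc2ccccc2)[C@@H](OCc2ccccc2)[C@H](O)[C@@H](CO)O1 | intermediate
4 | ethyl 2,3-di-O-benzyl-6-chloro-6-deoxy-1-thio-β-D-glucopyranoside | CCS[C@H]1[C@H](OCc2ccccc2)[C@@H](OCc2ccccc2)[C@H](O)[C@@H](CCl)O1 | intermediate
5 | ethyl 2,3-di-O-benzyl-4-O-(tert-butyldimethylsilyl)-6-chloro-6-deoxy-1-thio-β-D-glucopyranoside | CCS[C@H]1[C@H](OCc2ccccc2)[C@@H](OCc2ccccc2)[C@H](O[Si](C)(C)C(C)(C)C)[C@@H](CCl)O1 | intermediate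
6 | 2,3-di-O-benzyl-4-O-(tert-butyldimethylsilyl)-6-chloro-6-deoxy-D-glucopyranose (anomeric mixture) | OC1[C@H](OCc2ccccc2)[C@@H](OCc2ccccc2)[C@H](O[Si](C)(C)C(C)(C)C)[C@@H](CCl)O1 | intermediate
7 | (3S,4R,5R,6S)-1,3,4-tris(benzyloxy)-5-[(tert-butyldimethylsilyl)oxy]-7-chloroheptane-2,6-diol (both C2 epimers) | OC(COCc1ccccc1)[C@H](OCc1ccccc1)[C@@H](OCc1ccccc1)[C@H](O[Si](C)(C)C(C)(C)C)[C@H](O)CCl | intermediate
8 | (3R,4R,5S)-1,3,4-tris(benzyloxy)-5-[(tert-butyldimethylsilyl)oxy]-7-chloroheptane-2,6-dione | ClCC(=O)[C@@H](O[Si](C)(C)C(C)(C)C)[C@H](OCc1ccccc1)[C@@H](OCc1ccccc1)C(=O)COCc1ccccc1 | intermediate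
9 | cesium enolate of 8 at the chloromethyl ketone (C5–O−, C5=C6, either geometry) | [Cs+].[O-]C(=CCl)[C@@H](O[Si](C)(C)C(C)(C)C)[C@H](OCc1ccccc1)[C@@H](OCc1ccccc1)C(=O)COCc1ccccc1 | intermediate (not isolated)
10 | cesium 2,3-bis(benzyloxy)-1-[(benzyloxy)methyl]-4-[(tert-butyldimethylsilyl)oxy]-6-chloro-5-oxocyclohexan-1-olate (C1–O− on the α-face and C6–Cl trans-diaxial) | c1ccccc1CO[C@H]1[C@H](O[Si](C)(C)C(C)(C)C)C(=O)[C@@H](Cl)[C@@]([O-])(COCc2ccccc2)[C@@H]1OCc1ccccc1.[Cs+] | intermediate (not isolated)
11 | (1R,3S,4R,5R,6R)-4,5-bis(benzyloxy)-6-[(benzyloxy)methyl]-3-[(tert-butyldimethylsilyl)oxy]-7-oxabicyclo[4.1.0]heptan-2-one | c1ccccc1CO[C@H]2[C@H](O[Si](C)(C)C(C)(C)C)C(=O)[C@@H]3O[C@]3(COCc4ccccc4)[C@@H]2OCc5ccccc5 | intermediate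
12 | (1S,2S,3R,4R,5R,6S)-4,5-bis(benzyloxy)-6-[(benzyloxy)methyl]-3-[(tert-butyldimethylsilyl)oxy]-7-oxabicyclo[4.1.0]heptan-2-ol | c1ccccc1CO[C@H]1[C@H](O[Si](C)(C)C(C)(C)C)[C@@H](O)[C@@H]2O[C@]2(COCc2ccccc2)[C@@H]1OCc1ccccc1 | intermediate
13 | C5 tert-butyldimethylsilyl ether of 12 (C2, C3, C7 benzyl; C4, C5 silyl) | c1ccccc1CO[C@H]1[C@H](O[Si](C)(C)C(C)(C)C)[C@@H](O[Si](C)(C)C(C)(C)C)[C@@H]2O[C@]2(COCc2ccccc2)[C@@H]1OCc1ccccc1 | intermediate
14 | 4,5-bis-O-(tert-butyldimethylsilyl) C2,C3,C7-triol (1-hydroxymethyl-7-oxabicyclo[4.1.0]heptane-2,3-diol core, configuration as in 17) | O[C@H]1[C@H](O[Si](C)(C)C(C)(C)C)[C@@H](O[Si](C)(C)C(C)(C)C)[C@@H]2O[C@]2(CO)[C@@H]1O | intermediate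
15 | C7 benzoate of 14 | O[C@H]1[C@H](O[Si](C)(C)C(C)(C)C)[C@@H](O[Si](C)(C)C(C)(C)C)[C@@H]2O[C@]2(COC(=O)c2ccccc2)[C@@H]1O | intermediate
16 | C2,C3-diacetate of 15 (4,5-bis-O-silyl ether of 17) | CC(=O)O[C@H]1[C@H](O[Si](C)(C)C(C)(C)C)[C@@H](O[Si](C)(C)C(C)(C)C)[C@@H]2O[C@]2(COC(=O)c2ccccc2)[C@@H]1OC(C)=O | intermediate
17 | [(1S,2R,3S,4R,5R,6S)-2,3-diacetoxy-4,5-dihydroxy-7-oxabicyclo[4.1.0]heptan-1-yl]methyl benzoate | CC(=O)O[C@H]1[C@H](O)[C@@H](O)[C@@H]2O[C@]2(COC(=O)c2ccccc2)[C@@H]1OC(C)=O | target

## Step count and risks

Total: 14 steps. Longest linear sequence: 14 steps (1 → 17).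

**Step 8 (key step).** Enolisation may occur at C2, C4 or C7 instead of C6, because the acidity differences between the four α-positions of a 1,5-diketone are modest. The consequences would be β-elimination of the C3 benzyloxy group, epimerisation at C2 before the ring closes, or ring closure in the reverse sense (C7 onto the C5 carbonyl, with the chloride then closing a spiro-oxirane). The fallback separates carbocyclisation from oxirane formation and sets the oxirane face with a directing hydroxyl.
- It sets out from 8: radical dechlorination (Bu3SnH, AIBN) should give the methyl ketone, 1,3,4-tris(benzyloxy)-5-silyloxyheptane-2,6-dione F1.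
- Base-mediated aldol cyclisation, established for sugar-derived 1,5-diketones of this type, should give the tertiary β-hydroxy ketone F2.
- Dehydration (MsCl, Et3N) should give the enone F3.
- LiBH(s-Bu)3 should reduce the C5 carbonyl from the face opposite to the C4 silyloxy group, giving the pseudo-axial allylic alcohol F4 with its hydroxyl on the α-face.
- Henbest epoxidation (mCPBA) directed by that hydroxyl should give the α-epoxy alcohol F5.
- Dess–Martin oxidation returns to the route at 11.

**Step 9.** Hydride may be delivered from the face opposite to the oxirane oxygen (attack anti to the C6–O bond), which would give the C5 epimer. The fallback uses intramolecular delivery. It sets out from 11: HF·pyridine should remove the C4 silyl group to give the hydroxy epoxy ketone F6. Me4NBH(OAc)3 in MeCN/AcOH at −20 °C then binds the C4 oxygen and delivers hydride on the α-face, which should give the trans-4,5-diol F7. Double silylation (TBSOTf, 2,6-lutidine) returns to the route at 13.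

**Step 6.** Ring opening of the lactol may be incomplete, and the open-chain C5 alkoxide may close onto C6 with loss of chloride or pick up the neighbouring silyl group. The fallback keeps O5 inside the pyranose ring while the C1–C7 bond is made. It sets out from 6: Ac2O/DMSO oxidation should give the glucono-1,5-lactone F8. BnOCH2Li (from Bu3SnCH2OBn and n-BuLi, THF, −78 °C) should add once to give the hemiketal F9. NaBH4 in MeOH/THF reduces it through its open-chain hydroxy ketone form and returns to the route at 7.

**Step 14.** Cleavage of two hindered secondary silyl ethers may be slow, and forcing it invites acetyl migration onto the freed hydroxyls or opening of the oxirane by fluoride. The fallback exchanges the silyl groups for levulinates before any ester is present.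
- It sets out from 12: HF·pyridine should give the diol F7.
- Levulinic acid, diisopropylcarbodiimide and DMAP should give the bis-levulinate F10.
- Hydrogenolysis (H2, 10% Pd/C, EtOAc) should give the triol F11.
- Selective benzoylation should give the C7 benzoate F12, and acetylation the diacetate F13.
- Hydrazine acetate in pyridine/AcOH removes only the levulinates and returns to the route at 17.

## Further compounds

F1 | step 8 | (3R,4R,5S)-1,3,4-tris(benzyloxy)-5-[(tert-butyldimethylsilyl)oxy]heptane-2,6-dione | CC(=O)[C@@H](O[Si](C)(C)C(C)(C)C)[C@H](OCc1ccccc1)[C@@H](OCc1ccccc1)C(=O)COCc1ccccc1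
F2 | step 8 | 3,4-bis(benzyloxy)-5-[(benzyloxy)methyl]-2-[(tert-butyldimethylsilyl)oxy]-5-hydroxycyclohexanone (C1 hydroxyl on the α-face) | c1ccccc1CO[C@H]1[C@H](O[Si](C)(C)C(C)(C)C)C(=O)C[C@@](O)(COCc2ccccc2)[C@@H]1OCc1ccccc1
F3 | step 8 | 4,5-bis(benzyloxy)-3-[(benzyloxy)methyl]-6-[(tert-butyldimethylsilyl)oxy]cyclohex-2-enone | c1ccccc1CO[C@H]1[C@H](O[Si](C)(C)C(C)(C)C)C(=O)C=C(COCc2ccccc2)[C@@H]1OCc1ccccc1
F4 | step 8 | 4,5-bis(benzyloxy)-3-[(benzyloxy)methyl]-6-[(tert-butyldimethylsilyl)oxy]cyclohex-2-enol (C5 hydroxyl cis to the C4 silyloxy group) | c1ccccc1CO[C@H]1[C@H](O[Si](C)(C)C(C)(C)C)[C@H](O)C=C(COCc2ccccc2)[C@@H]1OCc1ccccc1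
F5 | step 8 | C5 epimer of 12 (hydroxyl cis to the oxirane oxygen) | c1ccccc1CO[C@H]1[C@H](O[Si](C)(C)C(C)(C)C)[C@H](O)[C@@H]2O[C@]2(COCc2ccccc2)[C@@H]1OCc1ccccc1
F6 | step 9 | 4,5-bis(benzyloxy)-6-[(benzyloxy)methyl]-3-hydroxy-7-oxabicyclo[4.1.0]heptan-2-one (11 without the silyl group) | c1ccccc1CO[C@H]1[C@H](O)C(=O)[C@@H]2O[C@]2(COCc2ccccc2)[C@@H]1OCc1ccccc1
F7 | step 9 | 4,5-bis(benzyloxy)-6-[(benzyloxy)methyl]-7-oxabicyclo[4.1.0]heptane-2,3-diol (trans-4,5-diol in route numbering, configuration as in 17) | c1ccccc1CO[C@H]1[C@H](O)[C@@H](O)[C@@H]2O[C@]2(COCc2ccccc2)[C@@H]1OCc1ccccc1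
F8 | step 6 | 2,3-di-O-benzyl-4-O-(tert-butyldimethylsilyl)-6-chloro-6-deoxy-D-glucono-1,5-lactone | O=C1[C@H](OCc2ccccc2)[C@@H](OCc2ccccc2)[C@H](O[Si](C)(C)C(C)(C)C)[C@@H](CCl)O1
F9 | step 6 | 1,3,4-tri-O-benzyl-5-O-(tert-butyldimethylsilyl)-7-chloro-7-deoxy-D-gluco-hept-2-ulopyranose (hemiketal, anomeric mixture) | OC1(COCc2ccccc2)[C@H](OCc2ccccc2)[C@@H](OCc2ccccc2)[C@H](O[Si](C)(C)C(C)(C)C)[C@@H](CCl)O1
F10 | step 14 | 4,5-bis-O-levulinoyl derivative of F7 | c1ccccc1CO[C@H]1[C@H](OC(=O)CCC(C)=O)[C@@H](OC(=O)CCC(C)=O)[C@@H]2O[C@]2(COCc2ccccc2)[C@@H]1OCc1ccccc1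
F11 | step 14 | 4,5-bis-O-levulinoyl C2,C3,C7-triol | O[C@H]1[C@H](OC(=O)CCC(C)=O)[C@@H](OC(=O)CCC(C)=O)[C@@H]2O[C@]2(CO)[C@@H]1O
F12 | step 14 | C7 benzoate of F11 | O[C@H]1[C@H](OC(=O)CCC(C)=O)[C@@H](OC(=O)CCC(C)=O)[C@@H]2O[C@]2(COC(=O)c2ccccc2)[C@@H]1O
F13 | step 14 | C2,C3-diacetate of F12 (4,5-bis-O-levulinoyl derivative of 17) | CC(=O)O[C@H]1[C@H](OC(=O)CCC(C)=O)[C@@H](OC(=O)CCC(C)=O)[C@@H]2O[C@]2(COC(=O)c2ccccc2)[C@@H]1OC(C)=O
A1 | alternative 1 | 2-ethenyl-2-[3-(benzyloxy)-1,2-bis(4-methoxybenzyloxy)pent-4-enyl]oxirane (both C1 epimers) | C=CC1(CO1)[C@H](OCc2ccc(OC)cc2)[C@@H](OCc2ccc(OC)cc2)[C@H](OCc2ccccc2)C=C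
A2 | alternative 1 | 4-ethenyl-4-[3-(benzyloxy)-1,2-bis(4-methoxybenzyloxy)pent-4-enyl]-1,3-dioxolan-2-one | C=C[C@@]1(COC(=O)O1)[C@H](OCc2ccc(OC)cc2)[C@@H](OCc2ccc(OC)cc2)[C@H](OCc2ccccc2)C=C
A3 | alternative 2 | 3,4-bis(benzyloxy)-5-(4-methoxybenzyloxy)-1-(trimethylsilyloxy)cyclopentene | COc1ccc(cc1)CO[C@H]2[C@H](OCc3ccccc3)[C@@H](OCc3ccccc3)C=C2O[Si](C)(C)C
A4 | alternative 2 | 4,5-bis(benzyloxy)-2-bromo-6-(4-methoxybenzyloxy)cyclohex-2-enone | COc1ccc(cc1)CO[C@H]2[C@H](OCc3ccccc3)[C@@H](OCc3ccccc3)C=C(Br)C2=O
A5 | alternative 3 | 5,6-bis(benzyloxy)-7,8-bis(4-methoxybenzyloxy)-1-oxaspiro[2.5]octan-4-yl methanesulfonate | COc1ccc(cc1)CO[C@H]2[C@H](OCc3ccccc3)[C@@H](OCc3ccccc3)[C@@H](OS(C)(=O)=O)[C@@]4(CO4)[C@@H]2OCc5ccc(OC)cc5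
A6 | alternative 3 | [4,5-bis(benzyloxy)-2,3-bis(4-methoxybenzyloxy)-7-oxabicyclo[4.1.0]heptan-1-yl]methyl benzoate | COc1ccc(cc1)CO[C@H]2[C@H](OCc3ccccc3)[C@@H](OCc3ccccc3)[C@@H]4O[C@]4(COC(=O)c5ccccc5)[C@@H]2OCc6ccc(OC)cc6
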